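The constants belong to no real substance.

The monomer units in a closed flask stay as charged, and each standing link makes one chain fewer, so the average length is units over units minus links.

first end groups 0.66 M; second end groups 0.627 M; time 12 min

    first end groups + second end groups → links + released group (k1 = 2.15 M⁻¹ s⁻¹)
    second end groups → decomposed reagent (k2 = 0.0114 s⁻¹)
    links → over-reaction product (k3 = 4.07 × 10⁻⁵ s⁻¹)

* whether the average number of monomer units in a chain (unreacted monomers counted as chains of one) reaches 30 by 12 min (yes / no)
* average number of monomer units in a chain (unreacted monomers counted as chains of one) at 12 min

- each molecule carries two end groups: a chain counts once for every two ends that are left, dead ends included; the units are half of the end groups of the two monomers charged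
- a link that another step uses up counts as cut, two dead ends; so do two ends of one kind that react with each other
- run time (flask): 12 min

This flask holds 0.643 M of units. The second end groups are the limiting reagent, 0.627 M against 0.66 M. My first guess turns each of them into a link, which gives a length of 39.0, above the 30 wanted.

But second end groups also decompose. At the start, step 1 uses them 120 times faster than step 2, which tempts me to drop the loss. I can't: that ratio falls as the first end groups fall, and the chains are a small difference of large numbers.

Dividing the two rates gives the loss exactly. I call k2/k1 the loss constant, the second end groups lost to decomposition per unit of ln(first end groups charged / first end groups left), 0.00530 M. Taking the fast step as finished, the first end groups left are the gap 0.0330 M plus the loss. Starting from the gap, I get a loss of 0.0159 M, then with 0.0489 M left 0.0138 M, then with 0.0468 M left 0.0140 M.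

So I reckon links at 0.613 M and the length at 21.1, less than 30. Cutting shortens it further, so I answer no.

Can I ignore the cutting? The half-life of links by step 3 is 4.7 h, long against 12 min. Yet I reckon it leaves 0.595 M of links, and every cut link is one chain more, so I commit to 13.3.

The forecast says no and 13.4, against my 13.3, on the grounds that the shortage of second end groups “caps the chain length near 20”, a cap I put at 21.1.

The simulation gives no and 13.4.

Taking away the step from second end groups to decomposed reagent lifts the length at 12 min from 13.4 to 18.6 and turns the answer on whether 30 is reached by then, though that run does not make it the main reason. In this flask the loss constant gave 0.0140 M lost, and the simulation holds 0.0140 M of decomposed reagent. In the neighbour flask with 2.6 M of first end groups, the loss constant gives 0.00146 M lost and a length of 1.60, against a simulated 0.00146 M and 1.60.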